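**Retrosynthetic overview**
1. Acyl-donor branch: (2R)-2-methylbutanoic acid 1 and tert-butyl N-hydroxy-N-methylcarbamate 2 give O-acyl carbamate 3, then N-methyl-O-acylhydroxylammonium chloride 4.
2. Core: (2S)-pinocembrin 5 is bought with rings A, B and C and with C2 in place. No ring is formed in the route and no phenol is protected.
3. Key disconnection: the C3–O bond. Salt 4 condenses with the C4 ketone of 5 to N-acyloxy enamine 6; a [3,3] shift gives 2,3-trans ketimine 7, which is hydrolysed to target 8.
4. Stereocenters: C2 comes from 5, the acyl α-carbon from 1, and C3 is set in the key step anti to the C2 phenyl.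

Assumption: (2S)-pinocembrin and (2R)-2-methylbutanoic acid are bought as single enantiomers (catalogue items) and their ee is checked on receipt.

**Step 1**
Reactants: 1 (2R)-2-methylbutanoic acid; 2 tert-butyl N-hydroxy-N-methylcarbamate
Product: 3 tert-butyl N-methyl-N-{[(2R)-2-methylbutanoyl]oxy}carbamate
Conditions: DCC (1.05 equiv), DMAP (5 mol%), CH2Cl2, 0 °C to rt, 4 h
Reagents that add atoms: none
Why: Steglich esterification of the acidic N–OH, the only nucleophilic site of 2; low DMAP loading at 0 °C keeps the α-stereocenter of 1 from epimerising through a ketene.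

**Step 2**
Reactants: 3 tert-butyl N-methyl-N-{[(2R)-2-methylbutanoyl]oxy}carbamate
Product: 4 N-methyl-O-[(2R)-2-methylbutanoyl]hydroxylammonium chloride
Conditions: HCl (4 M in dioxane, 5 equiv), 0 °C to rt, 3 h; Et2O trituration
Reagents that add atoms: hydrogen chloride, SMILES: Cl
Why: Anhydrous acidolysis of the tert-butyl carbamate (Boc cleavage) leaves nitrogen protonated, which blocks O-to-N acyl shift, and the salt precipitates; no stereocenter is touched.

**Step 3**
Reactants: 5 (2S)-5,7-dihydroxy-2-phenyl-2,3-dihydro-4H-chromen-4-one ((2S)-pinocembrin); 4 N-methyl-O-[(2R)-2-methylbutanoyl]hydroxylammonium chloride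
Product: 8 (2R,3R)-5,7-dihydroxy-4-oxo-2-phenyl-3,4-dihydro-2H-chromen-3-yl (2R)-2-methylbutanoate, via N-acyloxy enamine 6 (not isolated), via trans-ketimine 7 (not isolated)
Conditions: 4 (1.5 equiv), DMSO (2% H2O), 50 °C, 36 h; then 1 M HCl (aq)/THF, rt, 1 h
Reagents that add atoms: water, SMILES: O (the C4 carbonyl oxygen of 8 after hydrolysis of 7)
Why: Proposed new method: acyloxy transfer from an α-stereogenic aliphatic N-methyl-O-acylhydroxylammonium salt to C3–H of an unprotected 5,7-dihydroxyflavanone; 4 condenses with the C4 ketone (the iminium is stabilised by electron-rich ring A), loss of H3 gives N-acyloxy enamine 6, and a concerted [3,3]-sigmatropic shift breaks the weak N–O bond and joins the acyl carbonyl oxygen to C3 on the face anti to the C2 phenyl, so C3 is set 2,3-trans (3R in 8; the diequatorial isomer is also the thermodynamic one by iminium–enamine exchange), after which ketimine 7 is hydrolysed; no electrophilic halogen, peroxide or metal oxidant is present and no enolate or C3 leaving group is formed, so the free phenols, ring A and C2 should survive without E1cB ring opening or flavone formation; the closest known reaction type is the α-acyloxylation of simple aldehydes and ketones with N-methyl-O-benzoylhydroxylammonium chloride (and the acylation–rearrangement of ketonitrones), not shown on a chelated 5-hydroxychroman-4-one, with free phenols, with a C2 stereocenter directing C3, or with a chiral aliphatic acyl group.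

**Compound list**
1 | (2R)-2-methylbutanoic acid | CC[C@@H](C)C(=O)O | starting material
2 | tert-butyl N-hydroxy-N-methylcarbamate | CN(O)C(=O)OC(C)(C)C | starting material
3 | tert-butyl N-methyl-N-{[(2R)-2-methylbutanoyl]oxy}carbamate | CC[C@@H](C)C(=O)ON(C)C(=O)OC(C)(C)C | intermediate
4 | N-methyl-O-[(2R)-2-methylbutanoyl]hydroxylammonium chloride | CC[C@@H](C)C(=O)O[NH2+]C.[Cl-] | intermediate
5 | (2S)-5,7-dihydroxy-2-phenyl-2,3-dihydro-4H-chromen-4-one ((2S)-pinocembrin) | O=C1C[C@@H](c2ccccc2)Oc2cc(O)cc(O)c12 | starting material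
6 | (2S)-4-{methyl[(2R)-2-methylbutanoyloxy]amino}-2-phenyl-2H-chromene-5,7-diol (N-acyloxy enamine) | CC[C@@H](C)C(=O)ON(C)C1=C[C@@H](c2ccccc2)Oc2cc(O)cc(O)c12 | intermediate
7 | (2R,3S)-5,7-dihydroxy-4-(methylimino)-2-phenyl-3,4-dihydro-2H-chromen-3-yl (2R)-2-methylbutanoate (2,3-trans; the C3 descriptor differs from 8 only because C=N ranks below C2) | CC[C@@H](C)C(=O)O[C@H]1C(=NC)c2c(O)cc(O)cc2O[C@@H]1c1ccccc1 | intermediate
8 | (2R,3R)-5,7-dihydroxy-4-oxo-2-phenyl-3,4-dihydro-2H-chromen-3-yl (2R)-2-methylbutanoate | CC[C@@H](C)C(=O)O[C@H]1C(=O)c2c(O)cc(O)cc2O[C@@H]1c1ccccc1 | target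

**Step count**
Total steps: 3. Longest linear sequence: 3 (1 → 3 → 4 → 8).

**Steps most likely to fail**

Step 3 (the new step, highest risk). The chelated, vinylogous-ester-like C4 ketone may condense too slowly with the weakly nucleophilic reagent, or C2 may erode by retro-oxa-Michael opening of 6; the ee of 8 is checked by chiral HPLC. The fallback uses known chemistry, sets out from 5 and comes back at 8. Compound 5 is silylated at the 7-OH (TBSCl, imidazole, DMF, 0 °C) to (2S)-7-[(tert-butyldimethylsilyl)oxy]-5-hydroxy-2-phenyl-2,3-dihydro-4H-chromen-4-one F1. Soft enolisation (TMSOTf, Et3N, CH2Cl2, 0 °C) gives (2S)-7-[(tert-butyldimethylsilyl)oxy]-2-phenyl-4,5-bis[(trimethylsilyl)oxy]-2H-chromene F2. Rubottom oxidation with dimethyldioxirane (acetone, −40 °C, epoxide formed anti to the C2 phenyl) and citric acid/MeOH work-up give (2R,3R)-7-[(tert-butyldimethylsilyl)oxy]-3,5-dihydroxy-2-phenyl-2,3-dihydro-4H-chromen-4-one F3. Steglich esterification of the 3-OH with 1 (DCC, DMAP, CH2Cl2; the chelated 5-OH does not react) gives (2R,3R)-7-[(tert-butyldimethylsilyl)oxy]-5-hydroxy-4-oxo-2-phenyl-3,4-dihydro-2H-chromen-3-yl (2R)-2-methylbutanoate F4. Et3N·3HF in THF then frees the 7-OH to give 8.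

Step 2. The O-acyl group may shift to nitrogen (giving the N-methylhydroxamic acid) or hydrolyse while the Boc group leaves, and the salt may be hygroscopic. The fallback makes no O-acylhydroxylamine at all; it sets out from 5 and 1 and comes back at 6. Compound 5 is condensed with N-methylhydroxylamine hydrochloride in NaOAc/AcOH-buffered MeOH (pH about 5, 40 °C, so that ring C is not opened) to the ketonitrone (2S)-5,7-dihydroxy-N-methyl-2-phenyl-2,3-dihydro-4H-chromen-4-imine N-oxide F5. Acid 1 is converted with oxalyl chloride and catalytic DMF into (2R)-2-methylbutanoyl chloride F6. F6 acylates the nitrone oxygen of F5 at −40 °C in CH2Cl2 without base; the N-acyloxyiminium chloride loses HCl to give 6, and the route continues as in step 3.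

Step 1. N-acylurea formation or partial epimerisation of the α-carbon by DMAP may lower yield or ee. The fallback drops the carbamate carrier; it sets out from 1 and comes back at 4, bypassing 2, 3 and the Boc cleavage. Acid 1 is activated with 1,1'-carbonyldiimidazole in CH2Cl2 to (2R)-1-(1H-imidazol-1-yl)-2-methylbutan-1-one F7. F7 is treated with N-methylhydroxylamine hydrochloride and MeSO3H (1 equiv), so that nitrogen stays protonated and only the OH is acylated. A cold NaHCO3 wash followed at once by HCl in Et2O precipitates 4.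

**Further compounds**
F1 | step 3 | (2S)-7-[(tert-butyldimethylsilyl)oxy]-5-hydroxy-2-phenyl-2,3-dihydro-4H-chromen-4-one | O=C1C[C@@H](c2ccccc2)Oc2cc(O[Si](C)(C)C(C)(C)C)cc(O)c12
F2 | step 3 | (2S)-7-[(tert-butyldimethylsilyl)oxy]-2-phenyl-4,5-bis[(trimethylsilyl)oxy]-2H-chromene | C[Si](C)(C)OC1=C[C@@H](c2ccccc2)Oc2cc(O[Si](C)(C)C(C)(C)C)cc(O[Si](C)(C)C)c12
F3 | step 3 | (2R,3R)-7-[(tert-butyldimethylsilyl)oxy]-3,5-dihydroxy-2-phenyl-2,3-dihydro-4H-chromen-4-one | O[C@H]1C(=O)c2c(O)cc(O[Si](C)(C)C(C)(C)C)cc2O[C@@H]1c1ccccc1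
F4 | step 3 | (2R,3R)-7-[(tert-butyldimethylsilyl)oxy]-5-hydroxy-4-oxo-2-phenyl-3,4-dihydro-2H-chromen-3-yl (2R)-2-methylbutanoate | CC[C@@H](C)C(=O)O[C@H]1C(=O)c2c(O)cc(O[Si](C)(C)C(C)(C)C)cc2O[C@@H]1c1ccccc1
F5 | step 2 | (2S)-5,7-dihydroxy-N-methyl-2-phenyl-2,3-dihydro-4H-chromen-4-imine N-oxide | C[N+]([O-])=C1C[C@@H](c2ccccc2)Oc2cc(O)cc(O)c12
F6 | step 2 | (2R)-2-methylbutanoyl chloride | CC[C@@H](C)C(Cl)=O
F7 | step 1 | (2R)-1-(1H-imidazol-1-yl)-2-methylbutan-1-one | CC[C@@H](C)C(=O)n1ccnc1
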